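(Readings and results come from a simulation with made-up constants; noise was put on by code.)

The ratio of second end groups to first end groups charged was 0.750 in the autumn run and 1.00 in my flask, and I wanted to know whether that rise would use up the first end groups.

| setting | midnight | autumn | flask |
|---|---|---|---|
| first end groups | 0.20 M (in portions, 3) | 0.20 M (in portions, 3) | 0.20 M (in portions, 3) |
| second end groups | 0.10 M | 0.15 M | 0.200 M |
| protic impurity | 4 mM | 4 mM | 4.00 mM |
| remark | run made earlier; portions every 1.5 s | run made earlier; portions every 1.5 s | the portions of first end groups follow each other after 1.5 s, the first at the start |
| time |  |  | 12 min |

| run | time / min | first end groups / % | links / % |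
|---|---|---|---|
| midnight | 0.833 | 54 | 18 |
| midnight | 1.33 | 52 | 18 |
| midnight | 2.00 | 53 | 18 |
| midnight | 2.50 | 48 | 17 |
| midnight | 4.00 | 55 | 18 |
| midnight | 6.00 | 56 | 17 |
| midnight | 10.0 | 51 | 16 |
| autumn | 0.833 | 35 | 28 |
| autumn | 1.33 | 35 | 28 |
| autumn | 2.00 | 35 | 28 |
| autumn | 2.50 | 32 | 30 |
| autumn | 4.00 | 35 | 28 |
| autumn | 6.00 | 36 | 31 |
| autumn | 10.0 | 35 | 28 |

(scatter of a reading: 1.5 percentage points)

* which holds at 12 min: what has brought the reaction to rest, or that it has not come to rest (all of the first end groups has reacted / the second end groups has run out first / it is still moving / forward and back rates have come level)
* how much of the first end groups has reacted by 12 min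
* how much links there is at 12 min, in percent of the first end groups charged

- steps thought possible: 2 second end groups -> homo dimer; first end groups + second end groups -> links; first end groups + protic impurity -> quenched substrate; first end groups + second end groups -> rings
- the reaction counts as stopped when no species that holds the first end groups changes by six tenths of a point or more over the second half of the time

I counted turnovers. Autumn's readings stood flat from 0.833 min to 10.0 min, with a mean of 34.7% of the first end groups left. Setting aside what the protic impurity could quench, the reacted first end groups gave a reading of 0.844. I call this the coupling share: coupled concentration per c(second end groups) charged. Among the listed steps, the other route for second end groups was homo dimer.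

Midnight, with its mean of 52.7%, read 0.906, so the reading was lower in autumn, at the higher c(second end groups). A straight line through both gave 0.782 for my flask.

Second end groups, the limiting reagent, could then couple 0.156 M. That is less than the 0.196 M of first end groups open to coupling, so I expected this flask, like autumn, to stop with first end groups left. My count gave 80.2% reacted, 15 percentage points above autumn's reading.

The forecast was: the second end groups has run out first, 80% reacted, 39% links. Its ground for the loss was “That loss grows with loading, so I extrapolate about 22% at 0.20 M.”

The flask gave the second end groups has run out first, with 81.5% reacted and 39.9% links, while second end groups stood at 0% of their charge.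

    2 second end groups → homo dimer (k = 0.150 /M/s)
    first end groups + second end groups → links (k = 0.704 /M/s)
    first end groups + protic impurity → quenched substrate (k = 208 /M/s)
    first end groups + second end groups → rings, rate k4*[first end groups] as long as [second end groups] is above zero (k = 0.0482 /s)

The flask's coupling share came to 0.795, below autumn's reading of 0.844, and the flask's homo dimer path had half of its turnover behind it by 2.18 s, earlier than links at 4.01 s and rings at 7.94 s. For the neighbour charged with 0.080 M of second end groups, the same line through the runs gave a share of 0.930, and that neighbour reached 0.934, with 60.6% of its first end groups left.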